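**Plan**
- Retrosynthesis cuts, in order: the three O–benzyl bonds, the C3–O bond, the C4–C4a bond of ring C (arene acylation), the C2–O1 enol ether bond (phenol plus arylpropiolate), and the aryl–alkyne bond on ring B.
- Forward: the ring B iodide is made from isovanillin (steps 1–4) and alkynylated with ethyl propiolate (step 5). The ring A phenol is made from 3-hydroxy-4,5-dimethoxybenzaldehyde (steps 6–9) and added to the alkynoate (step 10).
- After saponification (step 11), ring C is closed onto ring A (step 12), C3 is hydroxylated (step 13) and the benzyl ethers are removed (step 14).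
- Enabling feature: C4a is the only hydrogen-bearing ring A carbon next to O1 (C8 carries a methoxy group). It lies between oxygenated C5 and C8a and para to the C7 methoxy, so the acylation that forms C4–C4a has a single possible site.
- Stereochemistry: the target has no stereocentre. The only stereo-element on the way is the alkene geometry of 15 and 16, which converges in the ring closure.

Key step: step 12

Remark: the 5-hydroxyl is carried as a benzyl ether rather than a methyl ether, so that one hydrogenolysis frees all three phenols and no selective demethylation is needed. Compounds 15–17 are drawn as the Z isomers expected from anti addition; any E isomer would be carried along.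

**Step 1**
Reactants: 1 isovanillin (3-hydroxy-4-methoxybenzaldehyde)
Product: 2 3-(benzyloxy)-4-methoxybenzaldehyde
Conditions: BnBr, K2CO3, DMF, rt
Reagents that add atoms: benzyl bromide, BrCc1ccccc1
Why: Williamson O-alkylation of the phenoxide with a benzylic halide should proceed cleanly.

**Step 2**
Reactants: 2 3-(benzyloxy)-4-methoxybenzaldehyde
Product: 4 3-(benzyloxy)-4-methoxyphenol, via aryl formate 3 (not isolated)
Conditions: mCPBA, CH2Cl2, 0 °C to rt; crude formate, K2CO3 (cat.), MeOH, rt
Reagents that add atoms: 3-chloroperoxybenzoic acid (mCPBA), OOC(=O)c1cccc(Cl)c1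
Why: Baeyer–Villiger (Dakin-type) oxidation, in which the aryl group made electron-rich by the para methoxy migrates in preference to hydrogen, followed by base-catalysed methanolysis of the formate.

**Step 3**
Reactants: 4 3-(benzyloxy)-4-methoxyphenol
Product: 5 2,4-bis(benzyloxy)-1-methoxybenzene
Conditions: BnBr, K2CO3, DMF, rt
Reagents that add atoms: benzyl bromide, BrCc1ccccc1
Why: Williamson O-benzylation of the new phenol.

**Step 4**
Reactants: 5 2,4-bis(benzyloxy)-1-methoxybenzene
Product: 6 1,5-bis(benzyloxy)-2-iodo-4-methoxybenzene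
Conditions: NIS, CF3CO2H (cat.), MeCN, 0 °C to rt
Reagents that add atoms: N-iodosuccinimide, O=C1CCC(=O)N1I
Why: Electrophilic aromatic iodination should occur at the carbon para to one benzyloxy and ortho to the other, because the only other doubly activated site is crowded between the two benzyloxy groups.

**Step 5**
Reactants: 6 1,5-bis(benzyloxy)-2-iodo-4-methoxybenzene; 7 ethyl propiolate
Product: 8 ethyl 3-[2,4-bis(benzyloxy)-5-methoxyphenyl]prop-2-ynoate
Conditions: PdCl2(PPh3)2 (cat.), CuI (cat.), K2CO3, THF, 65 °C, 7 in excess added in portions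
Reagents that add atoms: none
Why: Sonogashira coupling of an aryl iodide with a propiolate ester, using a carbonate base in place of an amine so that conjugate addition to and oligomerisation of the propiolate are held back.

**Step 6**
Reactants: 9 3-hydroxy-4,5-dimethoxybenzaldehyde
Product: 10 3,4-dimethoxy-5-(methoxymethoxy)benzaldehyde
Conditions: MOMCl, iPr2NEt, CH2Cl2, 0 °C to rt
Reagents that add atoms: chloromethyl methyl ether, COCCl
Why: Acetal protection of the phenol that will later become O1, with a group stable to peracid and base and removable beside a benzyl ether.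

**Step 7**
Reactants: 10 3,4-dimethoxy-5-(methoxymethoxy)benzaldehyde
Product: 12 3,4-dimethoxy-5-(methoxymethoxy)phenol, via aryl formate 11 (not isolated)
Conditions: mCPBA, CH2Cl2, 0 °C to rt; crude formate, K2CO3 (cat.), MeOH, rt
Reagents that add atoms: 3-chloroperoxybenzoic acid (mCPBA), OOC(=O)c1cccc(Cl)c1
Why: Baeyer–Villiger oxidation of a trialkoxybenzaldehyde (aryl migration) and formate methanolysis convert the formyl carbon into the oxygen that becomes the 5-O of the flavone.

**Step 8**
Reactants: 12 3,4-dimethoxy-5-(methoxymethoxy)phenol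
Product: 13 5-(benzyloxy)-1,2-dimethoxy-3-(methoxymethoxy)benzene
Conditions: BnBr, K2CO3, DMF, rt
Reagents that add atoms: benzyl bromide, BrCc1ccccc1
Why: Williamson O-benzylation of the free phenol.

**Step 9**
Reactants: 13 5-(benzyloxy)-1,2-dimethoxy-3-(methoxymethoxy)benzene
Product: 14 5-(benzyloxy)-2,3-dimethoxyphenol
Conditions: HCl (conc., few equiv), MeOH, 50 °C
Reagents that add atoms: none
Why: Acid-catalysed acetal exchange removes the methoxymethyl group, while aryl benzyl and methyl ethers are stable to methanolic HCl.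

**Step 10**
Reactants: 14 5-(benzyloxy)-2,3-dimethoxyphenol; 8 ethyl 3-[2,4-bis(benzyloxy)-5-methoxyphenyl]prop-2-ynoate
Product: 15 ethyl (Z)-3-[5-(benzyloxy)-2,3-dimethoxyphenoxy]-3-[2,4-bis(benzyloxy)-5-methoxyphenyl]prop-2-enoate
Conditions: Cs2CO3 (0.5 equiv), DMF, 90 °C
Reagents that add atoms: none
Why: Base-catalysed oxa-Michael addition of the phenoxide to the β-carbon of the alkynoate (the first stage of the Ruhemann flavone synthesis), with anti addition placing the aryloxy group cis to the ester.

**Step 11**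
Reactants: 15 ethyl (Z)-3-[5-(benzyloxy)-2,3-dimethoxyphenoxy]-3-[2,4-bis(benzyloxy)-5-methoxyphenyl]prop-2-enoate
Product: 16 (Z)-3-[5-(benzyloxy)-2,3-dimethoxyphenoxy]-3-[2,4-bis(benzyloxy)-5-methoxyphenyl]prop-2-enoic acid
Conditions: LiOH·H2O, THF/EtOH/H2O, 40 °C; then 1 M HCl to pH 3, 0 °C
Reagents that add atoms: lithium hydroxide, [Li+].[OH-]
Why: Saponification of the ester, with the β-carbon shielded from hydroxide by the donor aryloxy and aryl groups and a cold, brief acidification to spare the enol ether.

**Step 12**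
Reactants: 16 (Z)-3-[5-(benzyloxy)-2,3-dimethoxyphenoxy]-3-[2,4-bis(benzyloxy)-5-methoxyphenyl]prop-2-enoic acid
Product: 18 5-(benzyloxy)-2-[2,4-bis(benzyloxy)-5-methoxyphenyl]-7,8-dimethoxy-4H-chromen-4-one, via mixed trifluoroacetic anhydride 17 (not isolated)
Conditions: (CF3CO)2O (2 equiv), CH2Cl2, 0 °C to rt
Reagents that add atoms: none
Why: The acid and (CF3CO)2O form mixed anhydride 17, an acylium-type electrophile that attacks ring A at the carbon ortho to the enol ether oxygen, and loss of a proton restores aromaticity; this is an intramolecular Friedel–Crafts acylation, the classical closure of β-aryloxycinnamic acids to flavones. Ring C closes by a six-membered electrophilic aromatic substitution (formally 6-exo-trig at the acyl carbon) that forms the C4–C4a bond. No stereocentre is created. The step needs regioselective acylation, which the substrate secures: the other carbon ortho to the ether oxygen carries the future 8-methoxy group, the remaining free ring A carbon cannot be reached through a six-membered ring, and the attacked carbon is ortho to the benzyloxy and para to a methoxy group. The acid must lie cis to the aryloxy group; reversible C-protonation of the push-pull alkene by the CF3CO2H released should let any E acid isomerise to the reactive Z form, while ring B offers only a five-membered closure at a carbon meta to both benzyloxy groups. Anhydride activation without a Lewis acid is chosen so that the three benzyl ethers survive.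

**Step 13**
Reactants: 18 5-(benzyloxy)-2-[2,4-bis(benzyloxy)-5-methoxyphenyl]-7,8-dimethoxy-4H-chromen-4-one
Product: 20 5-(benzyloxy)-2-[2,4-bis(benzyloxy)-5-methoxyphenyl]-3-hydroxy-7,8-dimethoxy-4H-chromen-4-one, via flavone 2,3-epoxide 19 (not isolated)
Conditions: DMDO (acetone solution, excess), CH2Cl2, 0 °C to rt; then p-TsOH·H2O (cat.), CH2Cl2, rt
Reagents that add atoms: dimethyldioxirane, CC1(C)OO1
Why: Dioxirane epoxidation of the C2=C3 bond followed by acid-catalysed opening of the epoxide at C2 and loss of H3 gives the 3-hydroxyflavone (flavone-to-flavonol oxidation by way of the epoxide).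

**Step 14**
Reactants: 20 5-(benzyloxy)-2-[2,4-bis(benzyloxy)-5-methoxyphenyl]-3-hydroxy-7,8-dimethoxy-4H-chromen-4-one
Product: 21 2-(2,4-dihydroxy-5-methoxyphenyl)-3,5-dihydroxy-7,8-dimethoxy-4H-chromen-4-one (target)
Conditions: H2 (1 atm), 10% Pd/C, EtOAc/MeOH, rt
Reagents that add atoms: none
Why: Catalytic hydrogenolysis cleaves the three aryl benzyl ethers and should leave the methyl ethers and the tetrasubstituted, vinylogous-ester C2=C3 bond untouched.

**Compound list**
1 | isovanillin (3-hydroxy-4-methoxybenzaldehyde) | COc1ccc(C=O)cc1O | starting material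
2 | 3-(benzyloxy)-4-methoxybenzaldehyde | COc1ccc(C=O)cc1OCc1ccccc1 | intermediate
3 | 3-(benzyloxy)-4-methoxyphenyl formate | COc1ccc(OC=O)cc1OCc1ccccc1 | intermediate
4 | 3-(benzyloxy)-4-methoxyphenol | COc1ccc(O)cc1OCc1ccccc1 | intermediate
5 | 2,4-bis(benzyloxy)-1-methoxybenzene | COc1ccc(OCc2ccccc2)cc1OCc1ccccc1 | intermediate
6 | 1,5-bis(benzyloxy)-2-iodo-4-methoxybenzene | COc1cc(I)c(OCc2ccccc2)cc1OCc1ccccc1 | intermediate
7 | ethyl propiolate | C#CC(=O)OCC | starting material
8 | ethyl 3-[2,4-bis(benzyloxy)-5-methoxyphenyl]prop-2-ynoate | CCOC(=O)C#Cc1cc(OC)c(OCc2ccccc2)cc1OCc1ccccc1 | intermediate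
9 | 3-hydroxy-4,5-dimethoxybenzaldehyde | COc1cc(C=O)cc(O)c1OC | starting material
10 | 3,4-dimethoxy-5-(methoxymethoxy)benzaldehyde | COCOc1cc(C=O)cc(OC)c1OC | intermediate
11 | 3,4-dimethoxy-5-(methoxymethoxy)phenyl formate | COCOc1cc(OC=O)cc(OC)c1OC | intermediate
12 | 3,4-dimethoxy-5-(methoxymethoxy)phenol | COCOc1cc(O)cc(OC)c1OC | intermediate
13 | 5-(benzyloxy)-1,2-dimethoxy-3-(methoxymethoxy)benzene | COCOc1cc(OCc2ccccc2)cc(OC)c1OC | intermediate
14 | 5-(benzyloxy)-2,3-dimethoxyphenol | COc1cc(OCc2ccccc2)cc(O)c1OC | intermediate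
15 | ethyl (Z)-3-[5-(benzyloxy)-2,3-dimethoxyphenoxy]-3-[2,4-bis(benzyloxy)-5-methoxyphenyl]prop-2-enoate | CCOC(=O)/C=C(\Oc1cc(OCc2ccccc2)cc(OC)c1OC)c1cc(OC)c(OCc2ccccc2)cc1OCc1ccccc1 | intermediate
16 | (Z)-3-[5-(benzyloxy)-2,3-dimethoxyphenoxy]-3-[2,4-bis(benzyloxy)-5-methoxyphenyl]prop-2-enoic acid | OC(=O)/C=C(\Oc1cc(OCc2ccccc2)cc(OC)c1OC)c1cc(OC)c(OCc2ccccc2)cc1OCc1ccccc1 | intermediate
17 | mixed anhydride of acid 16 with trifluoroacetic acid | O=C(OC(=O)C(F)(F)F)/C=C(\Oc1cc(OCc2ccccc2)cc(OC)c1OC)c1cc(OC)c(OCc2ccccc2)cc1OCc1ccccc1 | intermediate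
18 | 5-(benzyloxy)-2-[2,4-bis(benzyloxy)-5-methoxyphenyl]-7,8-dimethoxy-4H-chromen-4-one | COc1cc(-c2cc(=O)c3c(OCc4ccccc4)cc(OC)c(OC)c3o2)c(OCc2ccccc2)cc1OCc1ccccc1 | intermediate
19 | 5-(benzyloxy)-2-[2,4-bis(benzyloxy)-5-methoxyphenyl]-2,3-epoxy-7,8-dimethoxy-2,3-dihydro-4H-chromen-4-one (racemic; the epoxide fusion can only be cis) | COc1cc(C23OC2C(=O)c2c(OCc4ccccc4)cc(OC)c(OC)c2O3)c(OCc2ccccc2)cc1OCc1ccccc1 | intermediate
20 | 5-(benzyloxy)-2-[2,4-bis(benzyloxy)-5-methoxyphenyl]-3-hydroxy-7,8-dimethoxy-4H-chromen-4-one | COc1cc(-c2oc3c(OC)c(OC)cc(OCc4ccccc4)c3c(=O)c2O)c(OCc2ccccc2)cc1OCc1ccccc1 | intermediate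
21 | 2-(2,4-dihydroxy-5-methoxyphenyl)-3,5-dihydroxy-7,8-dimethoxy-4H-chromen-4-one | COc1cc(-c2oc3c(OC)c(OC)cc(O)c3c(=O)c2O)c(O)cc1O | target

**Step count**
Total: 14 steps. Longest linear sequence: 10 steps (steps 1–5 and 10–14). The ring A branch (steps 6–9) joins at step 10.

**Steps most likely to fail**

Step 10. The conjugate addition may stall because the 2,4-dialkoxyaryl group feeds electron density into the alkyne, and the phenoxide may instead attack the ester carbonyl (acyl transfer). The fallback replaces conjugate addition by a metal-catalysed vinylic C–O coupling. It sets out from 8, which is hydroiodinated (NaI, AcOH, 80 °C) to ethyl (Z)-3-[2,4-bis(benzyloxy)-5-methoxyphenyl]-3-iodoprop-2-enoate F1. Ullmann-type coupling of F1 with phenol 14 (CuI, N,N-dimethylglycine, Cs2CO3, dioxane, 90 °C) would return to the route at 15.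

Step 12. The mixed anhydride of a vinylogous carbonate may be too weak an electrophile. Stronger acid could strip benzyl ethers or let the E acid lactonise onto the 2'-benzyloxy oxygen with loss of the benzyl group. The fallback makes the same C4–C4a bond with reversed polarity and no acid activation.
- From 8, aminolysis with MeNHOMe·HCl and iPrMgCl (THF, −20 °C) gives 3-[2,4-bis(benzyloxy)-5-methoxyphenyl]-N-methoxy-N-methylprop-2-ynamide F2.
- From 13, ortho-lithiation between the methoxymethoxy and benzyloxy groups (n-BuLi, THF, 0 °C) and addition to F2 gives 1-[6-(benzyloxy)-3,4-dimethoxy-2-(methoxymethoxy)phenyl]-3-[2,4-bis(benzyloxy)-5-methoxyphenyl]prop-2-yn-1-one F3.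
- HCl in MeOH removes the acetal to give 1-[6-(benzyloxy)-2-hydroxy-3,4-dimethoxyphenyl]-3-[2,4-bis(benzyloxy)-5-methoxyphenyl]prop-2-yn-1-one F4.
- Catalytic DMAP in DMF should close F4 by 6-endo-dig oxa-Michael addition, returning to the route at 18.

Step 13. Epoxidation of the electron-poor C2=C3 bond is slow, so oxidation of the electron-rich trialkoxyaryl rings or of benzylic C–H bonds may compete, and the epoxide may open along other paths. The fallback hydroxylates C3 through an anion. It sets out from 18: C3 lithiation (LDA, THF, −78 °C) and trapping with B(OMe)3 give, after aqueous work-up, [5-(benzyloxy)-2-[2,4-bis(benzyloxy)-5-methoxyphenyl]-7,8-dimethoxy-4-oxo-4H-chromen-3-yl]boronic acid F5. Oxidation of F5 (H2O2, AcOH, rt) returns to the route at 20.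

**Further compounds**
F1 | step 10 | ethyl (Z)-3-[2,4-bis(benzyloxy)-5-methoxyphenyl]-3-iodoprop-2-enoate | CCOC(=O)/C=C(\I)c1cc(OC)c(OCc2ccccc2)cc1OCc1ccccc1
F2 | step 12 | 3-[2,4-bis(benzyloxy)-5-methoxyphenyl]-N-methoxy-N-methylprop-2-ynamide | CON(C)C(=O)C#Cc1cc(OC)c(OCc2ccccc2)cc1OCc1ccccc1
F3 | step 12 | 1-[6-(benzyloxy)-3,4-dimethoxy-2-(methoxymethoxy)phenyl]-3-[2,4-bis(benzyloxy)-5-methoxyphenyl]prop-2-yn-1-one | COCOc1c(OC)c(OC)cc(OCc2ccccc2)c1C(=O)C#Cc1cc(OC)c(OCc2ccccc2)cc1OCc1ccccc1
F4 | step 12 | 1-[6-(benzyloxy)-2-hydroxy-3,4-dimethoxyphenyl]-3-[2,4-bis(benzyloxy)-5-methoxyphenyl]prop-2-yn-1-one | COc1cc(OCc2ccccc2)c(C(=O)C#Cc2cc(OC)c(OCc3ccccc3)cc2OCc2ccccc2)c(O)c1OC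
F5 | step 13 | [5-(benzyloxy)-2-[2,4-bis(benzyloxy)-5-methoxyphenyl]-7,8-dimethoxy-4-oxo-4H-chromen-3-yl]boronic acid | COc1cc(-c2oc3c(OC)c(OC)cc(OCc4ccccc4)c3c(=O)c2B(O)O)c(OCc2ccccc2)cc1OCc1ccccc1
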